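## Retrosynthetic overview

1. Target ⇒ O‑demethylation and decarboxylative rearomatisation of a 1‑alkyl‑3,5‑dimethoxycyclohexa‑2,5‑diene‑1‑carboxylic acid.
2. Key disconnection at the aryl–CH2 bond: dearomatising Birch reductive alkylation of 3,5‑dimethoxybenzoic acid with the complete C17 (Z,Z)‑bromo‑dienol, so that ring C‑1 itself becomes the nucleophile.
3. C17 bromo‑dienol ⇒ one‑pot double Z‑selective Wittig reaction, in which a symmetric C3 bis‑phosphonium salt is desymmetrised between 8‑bromooctanal and (S)‑5‑hydroxyhexanal (as its lactol).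
4. Lactol ⇒ (S)‑propylene oxide (source of the only stereocentre, S) plus an acetal‑bearing C3 Grignard reagent.
5. Rings: none is built. The benzene ring comes from the feedstock, is dearomatised in step 3 and rearomatised in step 4; a transient tetrahydropyranol ring forms in step 1 and is opened in step 2.

Assumption: 8‑bromooctanal, the C3 bis‑phosphonium salt and the dioxanylethyl Grignard solution are bought as catalogue items.

## Route

Step 1
Reactants: 1 (S)‑2‑methyloxirane [(S)‑propylene oxide]; 2 [2‑(1,3‑dioxan‑2‑yl)ethyl]magnesium bromide (0.5 M in THF)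
Product: 4 (6S)‑6‑methyltetrahydro‑2H‑pyran‑2‑ol (lactol form of (5S)‑5‑hydroxyhexanal; anomer mixture), via hydroxy acetal 3 (not isolated)
Conditions: CuBr·SMe2 (10 mol %), THF, −30 → 0 °C; then 2 M HCl, THF–H2O, rt, 4 h
Reagents that add atoms: water (O)
Why: Copper‑catalysed Grignard opening of the epoxide (SN2 at the unsubstituted CH2) leaves the C–O stereocentre of 1 untouched (S), and aqueous acid then hydrolyses the dioxane through the internal hydroxyl (trans‑acetalisation, then hydrolysis) to the six‑membered lactol.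

Step 2
Reactants: 4 (6S)‑6‑methyltetrahydro‑2H‑pyran‑2‑ol; 5 propane‑1,3‑diylbis(triphenylphosphonium) dibromide; 6 8‑bromooctanal
Product: 9 (2S,6Z,9Z)‑17‑bromoheptadeca‑6,9‑dien‑2‑ol, via mono‑ylide 7 (not isolated), via bromoalkenylphosphonium salt 8 (not isolated)
Conditions: 5, NaN(SiMe3)2 (1.0 equiv), THF, 0 °C → rt, 1 h; −78 °C, 6 (1.0 equiv), then → 0 °C; −78 °C, NaN(SiMe3)2 (2.1 equiv), then 4 (1.1 equiv), −78 °C → rt; H2O
Reagents that add atoms: none
Why: Sequential double Wittig olefination from one symmetric C3 bis‑phosphonium salt: one equivalent of base gives mono‑ylide 7 (the second P–CH2 is less acidic once the first is an ylide), which adds to 6 at −78 °C, and the remaining phosphonium 8 is then deprotonated and condensed with the open hydroxy‑aldehyde form of lactol 4; lithium‑free non‑stabilised ylides give the Z‑alkenes through kinetically formed cis‑oxaphosphetanes, and the carbinol stereocentre is not touched.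

Step 3
Reactants: 9 (2S,6Z,9Z)‑17‑bromoheptadeca‑6,9‑dien‑2‑ol; 10 3,5‑dimethoxybenzoic acid
Product: 12 1‑[(8Z,11Z,16S)‑16‑hydroxyheptadeca‑8,11‑dien‑1‑yl]‑3,5‑dimethoxycyclohexa‑2,5‑diene‑1‑carboxylic acid, via dilithium dienolate 11 (not isolated)
Conditions: 10 (1.5 equiv), Li (4.8 equiv), NH3(l)–THF, −78 °C; isoprene until colourless; then 9 (1.0 equiv, pre‑treated with LiN(SiMe3)2, 1.0 equiv, THF, −78 °C), −78 → −33 °C, 1 h; solid NH4Cl; −NH3; cold pH 5 phosphate buffer–EtOAc; crude acid used directly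
Reagents that add atoms: none
Why: Birch reductive alkylation: Li in NH3 reduces the benzoate to the cross‑conjugated dienolate 11 (C‑4 protonated by NH3, both methoxy groups on enol‑ether carbons), which is C‑alkylated at C‑1 by the primary bromide in an SN2 reaction; the hydroxyl of 9 is masked as its lithium alkoxide, the non‑conjugated Z‑alkenes are not reduced once the blue colour is discharged, and the new quaternary carbon lies on a mirror plane of the ring so no stereocentre is created.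

Step 4
Reactants: 12 1‑[(8Z,11Z,16S)‑16‑hydroxyheptadeca‑8,11‑dien‑1‑yl]‑3,5‑dimethoxycyclohexa‑2,5‑diene‑1‑carboxylic acid
Product: 13 (2S,6Z,9Z)‑17‑(3,5‑dimethoxyphenyl)heptadeca‑6,9‑dien‑2‑ol
Conditions: Pb(OAc)4 (1.05 equiv), CH2Cl2, −20 → 0 °C, 30 min
Reagents that add atoms: none
Why: Oxidative decarboxylation of a 1‑alkyl‑1,4‑dihydrobenzoic acid: the tetravalent lead carboxylate loses CO2 to give a cyclohexadienyl cation stabilised by both methoxy groups, which loses the C‑4 proton and rearomatises; at −20 to 0 °C this is far faster than attack of Pb(OAc)4 on the secondary alcohol or the isolated alkenes, and no stereocentre is involved.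

Step 5
Reactants: 13 (2S,6Z,9Z)‑17‑(3,5‑dimethoxyphenyl)heptadeca‑6,9‑dien‑2‑ol
Product: 14 Hansfordiol D = 5‑[(8Z,11Z,16S)‑16‑hydroxyheptadeca‑8,11‑dien‑1‑yl]benzene‑1,3‑diol
Conditions: MeMgI (10 equiv, 3 M in Et2O), Et2O stripped, neat melt, 160 °C, 30 min, Ar; then Et2O, 1 M HCl, 0 °C
Reagents that add atoms: none
Why: Aryl methyl ether cleavage in a methylmagnesium iodide melt (magnesium coordinates the ether oxygen and iodide attacks the O‑methyl carbon in an SN2 reaction), a non‑acidic method that tolerates isolated alkenes; the secondary alcohol is carried as its magnesium alkoxide and the Z‑alkenes and the S‑centre are not touched.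

## Compound list

1 | (S)‑2‑methyloxirane | C[C@H]1CO1 | starting material
2 | [2‑(1,3‑dioxan‑2‑yl)ethyl]magnesium bromide | Br[Mg]CCC1OCCCO1 | starting material
3 | (2S)‑5‑(1,3‑dioxan‑2‑yl)pentan‑2‑ol | C[C@H](O)CCCC1OCCCO1 | intermediate
4 | (6S)‑6‑methyltetrahydro‑2H‑pyran‑2‑ol (anomer mixture) | C[C@H]1CCCC(O)O1 | intermediate
5 | propane‑1,3‑diylbis(triphenylphosphonium) dibromide | [Br-].[Br-].c1ccccc1[P+](c1ccccc1)(c1ccccc1)CCC[P+](c1ccccc1)(c1ccccc1)c1ccccc1 | starting material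
6 | 8‑bromooctanal | O=CCCCCCCCBr | starting material
7 | triphenyl[3‑(triphenyl‑λ5‑phosphanylidene)propyl]phosphonium bromide (mono‑ylide) | [Br-].c1ccccc1P(c1ccccc1)(c1ccccc1)=CCC[P+](c1ccccc1)(c1ccccc1)c1ccccc1 | intermediate
8 | [(3Z)‑11‑bromoundec‑3‑en‑1‑yl]triphenylphosphonium bromide | [Br-].BrCCCCCCC/C=C\CC[P+](c1ccccc1)(c1ccccc1)c1ccccc1 | intermediate
9 | (2S,6Z,9Z)‑17‑bromoheptadeca‑6,9‑dien‑2‑ol | C[C@H](O)CCC/C=C\C/C=C\CCCCCCCBr | intermediate
10 | 3,5‑dimethoxybenzoic acid | COc1cc(OC)cc(C(=O)O)c1 | starting material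
11 | dilithium 3,5‑dimethoxycyclohexa‑2,5‑dien‑1‑ide‑1‑carboxylate | [Li+].[Li+].COC1=C[C-](C(=O)[O-])C=C(OC)C1 | intermediate
12 | 1‑[(8Z,11Z,16S)‑16‑hydroxyheptadeca‑8,11‑dien‑1‑yl]‑3,5‑dimethoxycyclohexa‑2,5‑diene‑1‑carboxylic acid | C[C@H](O)CCC/C=C\C/C=C\CCCCCCCC1(C(=O)O)C=C(OC)CC(OC)=C1 | intermediate
13 | (2S,6Z,9Z)‑17‑(3,5‑dimethoxyphenyl)heptadeca‑6,9‑dien‑2‑ol | C[C@H](O)CCC/C=C\C/C=C\CCCCCCCc1cc(OC)cc(OC)c1 | intermediate
14 | Hansfordiol D, 5‑[(8Z,11Z,16S)‑16‑hydroxyheptadeca‑8,11‑dien‑1‑yl]benzene‑1,3‑diol | C[C@H](O)CCC/C=C\C/C=C\CCCCCCCc1cc(O)cc(O)c1 | target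

## Step count and risks

Total step count: 5. Longest linear sequence: 5 steps (1 → 4 → 9 → 12 → 13 → 14).

The three steps most likely to fail:

**Step 2 (one‑pot double Wittig).** Proton exchange between ylide and phosphonium species can scramble the two aldehydes into symmetrical dienes, and the ylide can attack the primary bromide. The fallback brings the C3 unit in unsymmetrically and stepwise; it sets out from lactol 4 and comes back at 9. Wittig reaction of 4 with the ylide of commercial [2‑(1,3‑dioxolan‑2‑yl)ethyl]triphenylphosphonium bromide (2.2 equiv, NaN(SiMe3)2, THF, −78 °C → rt) gives (2S,6Z)‑8‑(1,3‑dioxolan‑2‑yl)oct‑6‑en‑2‑ol F1. Brief acetal hydrolysis (TsOH·H2O, wet acetone, 40 °C) gives the sensitive β,γ‑unsaturated aldehyde (3Z,8S)‑8‑hydroxynon‑3‑enal F2, which is used crude at once. A second Z‑selective Wittig reaction with the ylide of (8‑bromooctyl)triphenylphosphonium bromide F3 (made from 1,8‑dibromooctane, 3 equiv, and PPh3 in toluene at 110 °C; 2.2 equiv of ylide, NaN(SiMe3)2, THF, −78 °C → 0 °C, the extra equivalent taking the hydroxyl proton) returns to 9.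

**Step 3 (reductive alkylation with the elaborated bromide).** The free hydroxyl can quench the dienolate, LiNH2 can move the skipped diene into conjugation, and the valuable bromide may alkylate poorly. The fallback moves the dearomatising alkylation to the front with a robust electrophile and builds the diene last; it sets out from 10 and comes back at 13. Li, NH3–THF, −78 °C on 10, then 9‑bromonon‑1‑ene, gives 3,5‑dimethoxy‑1‑(non‑8‑en‑1‑yl)cyclohexa‑2,5‑diene‑1‑carboxylic acid F4. Pb(OAc)4 in CH2Cl2 rearomatises it to 1,3‑dimethoxy‑5‑(non‑8‑en‑1‑yl)benzene F5. OsO4 (2 mol %)–NaIO4, 2,6‑lutidine, dioxane–H2O cleaves the terminal alkene to 8‑(3,5‑dimethoxyphenyl)octanal F6. The sequential double Wittig of step 2, run with F6 in place of 6 (through 7 and [(3Z)‑11‑(3,5‑dimethoxyphenyl)undec‑3‑en‑1‑yl]triphenylphosphonium bromide F7) and then lactol 4, gives 13. This order also keeps the diene away from Pb(OAc)4.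

**Step 5 (demethylation in the Grignard melt).** The 160 °C melt may isomerise the skipped diene or stop at the mono‑methyl ether. The fallback changes the phenol protection to one that leaves under mild acid while keeping the dearomatising alkylation; it sets out from 9 and comes back at 14. Methyl 3,5‑dihydroxybenzoate is converted (MOMCl, iPr2NEt, CH2Cl2) into methyl 3,5‑bis(methoxymethoxy)benzoate F8 and saponified (LiOH, THF–H2O) to 3,5‑bis(methoxymethoxy)benzoic acid F9. Bromide 9 is used in the reductive alkylation of step 3 with F9 to give 1‑[(8Z,11Z,16S)‑16‑hydroxyheptadeca‑8,11‑dien‑1‑yl]‑3,5‑bis(methoxymethoxy)cyclohexa‑2,5‑diene‑1‑carboxylic acid F10. Pb(OAc)4 (solid NaHCO3, CH2Cl2, −20 °C) gives (2S,6Z,9Z)‑17‑[3,5‑bis(methoxymethoxy)phenyl]heptadeca‑6,9‑dien‑2‑ol F11. HCl (catalytic) in MeOH at 40 °C removes both methoxymethyl groups and gives 14.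

## Further compounds

F1 | step 2 | (2S,6Z)‑8‑(1,3‑dioxolan‑2‑yl)oct‑6‑en‑2‑ol | C[C@H](O)CCC/C=C\CC1OCCO1
F2 | step 2 | (3Z,8S)‑8‑hydroxynon‑3‑enal | C[C@H](O)CCC/C=C\CC=O
F3 | step 2 | (8‑bromooctyl)triphenylphosphonium bromide | [Br-].BrCCCCCCCC[P+](c1ccccc1)(c1ccccc1)c1ccccc1
F4 | step 3 | 3,5‑dimethoxy‑1‑(non‑8‑en‑1‑yl)cyclohexa‑2,5‑diene‑1‑carboxylic acid | C=CCCCCCCCC1(C(=O)O)C=C(OC)CC(OC)=C1
F5 | step 3 | 1,3‑dimethoxy‑5‑(non‑8‑en‑1‑yl)benzene | C=CCCCCCCCc1cc(OC)cc(OC)c1
F6 | step 3 | 8‑(3,5‑dimethoxyphenyl)octanal | O=CCCCCCCCc1cc(OC)cc(OC)c1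
F7 | step 3 | [(3Z)‑11‑(3,5‑dimethoxyphenyl)undec‑3‑en‑1‑yl]triphenylphosphonium bromide | [Br-].COc1cc(OC)cc(CCCCCCC/C=C\CC[P+](c2ccccc2)(c2ccccc2)c2ccccc2)c1
F8 | step 5 | methyl 3,5‑bis(methoxymethoxy)benzoate | COCOc1cc(OCOC)cc(C(=O)OC)c1
F9 | step 5 | 3,5‑bis(methoxymethoxy)benzoic acid | COCOc1cc(OCOC)cc(C(=O)O)c1
F10 | step 5 | 1‑[(8Z,11Z,16S)‑16‑hydroxyheptadeca‑8,11‑dien‑1‑yl]‑3,5‑bis(methoxymethoxy)cyclohexa‑2,5‑diene‑1‑carboxylic acid | C[C@H](O)CCC/C=C\C/C=C\CCCCCCCC1(C(=O)O)C=C(OCOC)CC(OCOC)=C1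
F11 | step 5 | (2S,6Z,9Z)‑17‑[3,5‑bis(methoxymethoxy)phenyl]heptadeca‑6,9‑dien‑2‑ol | C[C@H](O)CCC/C=C\C/C=C\CCCCCCCc1cc(OCOC)cc(OCOC)c1
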